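**Strategy.** The plan rests on disconnecting C3–C4 of the upper cyclopentenone (C1–C5). What remains is a (Z)-2,5-dienoyl chloride in which the cyclohexene C1=C2 bond holds the C3 acyl group and the C5 vinyl group cis. One palladium-catalysed acyl-Heck cyclisation closes this ring and creates the C4=C15 methylene and the cross-conjugated dienone at once. The precursor comes from Diels–Alder union of dehydrozaluzanin C (C4′=C15′) with a seco-dienal cut from the same dehydrocostus lactone pool; its C5 is rebuilt with inversion by decarboxylative vinylation, and C10 is set by enal reconjugation before ring closure.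

Key step: step 10

Remark: guaianolide numbering is used (C1–C15 upper unit, primed locants lower unit); α/β as in dehydrocostus lactone (H-1α, H-5α, H-6β, H-7α).
Remark: in the target the upper H-5 is β (cis to H-6, 5S), opposite to dehydrocostus lactone, so this centre is rebuilt in step 5; the upper H-10 is α (10R) and C4′ is R.
Assumption: dehydrocostus lactone (1) is taken as commercially available.

Step 1
Reactants: 1 dehydrocostus lactone
Product: 2 3-epizaluzanin C (3α-hydroxydehydrocostus lactone, 3R)
Conditions: SeO2 (0.5 equiv), tBuOOH, CH2Cl2, 0 °C to rt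
Reagents that add atoms: tert-butyl hydroperoxide CC(C)(C)OO
Why: Allylic oxidation (ene reaction then [2,3]-shift) should hydroxylate the C3 methylene next to C4=C15 from the open α-face; the C3 configuration is lost later and is immaterial.

Step 2
Reactants: 2 3-epizaluzanin C (part of the material)
Product: 3 dehydrozaluzanin C (3-oxo-guaia-4(15),10(14),11(13)-trien-12,6α-olide)
Conditions: DMP, CH2Cl2, 0 °C to rt
Reagents that add atoms: none
Why: Hypervalent-iodine oxidation of the secondary allylic alcohol should give the enone without touching the exocyclic alkenes or any stereocenter.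

Step 3
Reactants: 2 3-epizaluzanin C
Product: 4 4α,15-epoxy-3α-hydroxy-guaia-10(14),11(13)-dien-12,6α-olide
Conditions: VO(acac)2 (5 mol %), tBuOOH, CH2Cl2, 0 °C to rt
Reagents that add atoms: tert-butyl hydroperoxide CC(C)(C)OO
Why: Hydroxyl-directed vanadium-catalysed epoxidation should affect only the allylic C4=C15 bond and deliver oxygen syn to the 3α-hydroxyl; both new centres are removed in step 4.

Step 4
Reactants: 4 epoxy alcohol
Product: 5 seco acid–aldehyde (cycloheptane C1, C5–C10 with the trans-fused α-methylene lactone at C6/C7, 10-methylidene, β-2-oxoethyl at C1, β-CO2H at C5; H-1α, H-5α)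
Conditions: H5IO6 (2.5 equiv), THF/H2O, 0 °C to rt
Reagents that add atoms: water O
Why: Periodic acid should hydrolyse the epoxide to the 3,4,15-triol and cleave it twice (glycol cleavage, then α-ketol cleavage), excising C15 as formaldehyde and leaving C3 as aldehyde and C4 as carboxylic acid while C1, C5, C6 and C7 stay untouched.

Step 5
Reactants: 5 seco acid–aldehyde
Product: 7 C5-vinyl seco-aldehyde (as 5, but C5 carries an α-ethenyl group, the new C4=C15; H-5β, cis to H-6β), via redox-active phthalimide ester 6 (not isolated)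
Conditions: N-hydroxyphthalimide, N,N'-diisopropylcarbodiimide, DMAP (cat.), CH2Cl2, 0 °C to rt; solvent switch to DMA; vinyl bromide (THF solution), NiBr2·glyme (10 mol %), 4,4'-di-tert-butyl-2,2'-bipyridine, Zn dust, rt
Reagents that add atoms: vinyl bromide C=CBr
Why: Nickel-catalysed reductive decarboxylative alkenylation: the C5 radical formed by loss of CO2 should be captured by the vinylnickel species on the α-face, anti to the pseudo-axial C1 side chain (β) and to axial H-6, so the vinyl group ends cis to O6 (H-5β), as the target requires.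

Step 6
Reactants: 7 C5-vinyl seco-aldehyde
Product: 8 (2E)-seco-dienal (C3HO–C2H=C1 conjugated with C10=C14; formyl trans to C10, cis to C5)
Conditions: IBX (2.5 equiv), DMSO/fluorobenzene, 65 °C
Reagents that add atoms: none
Why: IBX α,β-dehydrogenation of the aldehyde should remove H-2 and the allylic H-1 to give the conjugated dienal; the E isomer is expected because H-5 can then eclipse the formyl group (least A(1,3) strain); the C1 stereocenter of 1 is deliberately destroyed here.

Step 7
Reactants: 8 (2E)-seco-dienal; 3 dehydrozaluzanin C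
Product: 9 Diels–Alder adduct (spiro cyclohexene with new C2–C4′ and C14–C15′ bonds, C1=C10 alkene, formyl on C2; C4′ R; C2 epimers)
Conditions: toluene, BHT (cat.), 90 °C, sealed tube
Reagents that add atoms: none
Why: Intermolecular Diels–Alder reaction with "ortho" regiochemistry (the remote diene terminus C14 bonds to the enone β-carbon C15′) should proceed on the α-face of the exocyclic enone, anti to the cis-fused cycloheptane, which sets C4′ (R); the C2 configuration is lost in step 8.

Step 8
Reactants: 9 Diels–Alder adduct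
Product: 10 conjugated enal (C1=C2, H-10α, 10R)
Conditions: DBU (0.1 equiv), CH2Cl2, 0 °C
Reagents that add atoms: none
Why: Base-mediated reconjugation (α-deprotonation at C2, γ-protonation at C10) should give the tetrasubstituted enal as in the α- to β-cyclocitral isomerisation; with H-5 held in the enal plane by A(1,3) strain, C10 should protonate axially on the face of the C5 vinyl group, giving 10R, the epimer whose cycloheptane is an unstrained twist-chair in the open enal.

Step 9
Reactants: 10 conjugated enal
Product: 11 conjugated carboxylic acid (C3 acid on C2)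
Conditions: NaClO2, NaH2PO4, 2-methyl-2-butene, tBuOH/H2O, 0 °C to rt
Reagents that add atoms: sodium chlorite [Na+].[O-]Cl=O
Why: Pinnick oxidation should convert the hindered enal to the acid under buffered conditions that leave the alkenes, ketone and lactones alone and do not enolise toward C5 or C10.

Step 10
Reactants: 11 conjugated carboxylic acid
Product: 13 target CNP0221188.1, via acid chloride 12 (not isolated)
Conditions: 1-chloro-N,N,2-trimethylprop-1-en-1-amine, CH2Cl2, 0 °C; then Pd(PPh3)4 (10 mol %), 2,6-lutidine, MeCN/benzene, 25–40 °C, argon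
Reagents that add atoms: none
Why: Zerovalent palladium should insert into the C3–Cl bond of 12, the acylpalladium chloride adds across the C5 vinyl group (C3–C4 bond), syn β-hydride elimination of H-4 from the C15–Pd intermediate releases the C4=C15 methylene, and 2,6-lutidine takes up HCl to return the catalyst. The closest known reaction type is the intramolecular acyl-Heck (acylpalladation–dehydropalladation) cyclisation of (Z)-2,5-dienoyl chlorides to 5-methylenecyclopent-2-enones. The only ring closed is the cyclopentenone C1–C5, by 5-exo-trig insertion. No stereocenter is created: C5 and C10 are carried unchanged from steps 5 and 8, and C4 ends sp2. The step needs 5-exo rather than 6-endo insertion, insertion faster than decarbonylation, and no epimerisation of the acidic C5–H. The cyclohexene C1=C2 bond fixes the acyl group and C5 cis, only H-4 is available for β-elimination, and the weak hindered base and low temperature protect C5.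

**Compound list**

1 | dehydrocostus lactone | C=C1CC[C@H]2C(=C)CC[C@H]3C(=C)C(=O)O[C@@H]3[C@@H]12 | starting material
2 | 3-epizaluzanin C (3α-hydroxy, 3R) | C=C1[C@H](O)C[C@H]2C(=C)CC[C@H]3C(=C)C(=O)O[C@@H]3[C@@H]12 | intermediate
3 | dehydrozaluzanin C | C=C1C(=O)C[C@H]2C(=C)CC[C@H]3C(=C)C(=O)O[C@@H]3[C@@H]12 | intermediate
4 | 4α,15-epoxy-3α-hydroxy-guaia-10(14),11(13)-dien-12,6α-olide | C1O[C@@]12[C@H](O)C[C@H]3C(=C)CC[C@H]4C(=C)C(=O)O[C@@H]4[C@@H]23 | intermediate
5 | seco acid–aldehyde (C1 β-CH2CHO, C5 β-CO2H) | O=CC[C@H]1C(=C)CC[C@H]2C(=C)C(=O)O[C@@H]2[C@H]1C(=O)O | intermediate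
6 | N-(acyloxy)phthalimide ester of 5 | O=CC[C@H]1C(=C)CC[C@H]2C(=C)C(=O)O[C@@H]2[C@H]1C(=O)ON1C(=O)c2ccccc2C1=O | intermediate
7 | C5-vinyl seco-aldehyde (vinyl α, H-5β) | O=CC[C@H]1C(=C)CC[C@H]2C(=C)C(=O)O[C@@H]2[C@@H]1C=C | intermediate
8 | (2E)-seco-dienal | O=C/C=C1/C(=C)CC[C@H]2C(=C)C(=O)O[C@@H]2[C@@H]1C=C | intermediate
9 | Diels–Alder adduct (C1=C10, C2–CHO, C2 unspecified, C4′ R) | O=CC1C2=C(CC[C@H]3C(=C)C(=O)O[C@@H]3[C@@H]2C=C)CC[C@]14C(=O)C[C@H]5C(=C)CC[C@H]6C(=C)C(=O)O[C@@H]6[C@H]54 | intermediate
10 | conjugated enal (C1=C2, 10R) | O=CC1=C2[C@H](CC[C@H]3C(=C)C(=O)O[C@@H]3[C@@H]2C=C)CC[C@]14C(=O)C[C@H]5C(=C)CC[C@H]6C(=C)C(=O)O[C@@H]6[C@H]54 | intermediate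
11 | conjugated carboxylic acid | O=C(O)C1=C2[C@H](CC[C@H]3C(=C)C(=O)O[C@@H]3[C@@H]2C=C)CC[C@]14C(=O)C[C@H]5C(=C)CC[C@H]6C(=C)C(=O)O[C@@H]6[C@H]54 | intermediate
12 | acid chloride of 11 | O=C(Cl)C1=C2[C@H](CC[C@H]3C(=C)C(=O)O[C@@H]3[C@@H]2C=C)CC[C@]14C(=O)C[C@H]5C(=C)CC[C@H]6C(=C)C(=O)O[C@@H]6[C@H]54 | intermediate
13 | CNP0221188.1 | C=C1C(=O)C2=C3[C@H](CC[C@H]4C(=C)C(=O)O[C@@H]4[C@H]13)CC[C@]21C(=O)C[C@H]2C(=C)CC[C@H]3C(=C)C(=O)O[C@@H]3[C@H]21 | target

Total step count: 10. Longest linear sequence: 9 steps (1, 3, 4, 5, 6, 7, 8, 9, 10); step 2 supplies the dienophile.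

**Steps most likely to fail**

Step 10. The product carries a strained cycloheptane (C6 and C9 on opposite faces of the enone plane), so insertion may be slow. Decarbonylation of the acylpalladium or base-induced epimerisation at C5 could then take over. The fallback sets out from 11 and returns at 13. Acid 11 is converted with (PhSe)2 and PBu3 into the Se-phenyl selenoester F1. Photolysis in benzene with catalytic (Bu3Sn)2 generates the acyl radical, which should cyclise 5-exo onto the vinyl group with phenylseleno group transfer to give the 15-phenylselanyl-4,15-dihydro ketone F2. Oxidation with H2O2/pyridine at 0 °C and selenoxide syn-elimination toward H-4 then gives 13 without any amine base.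

Step 5. Radical capture may show poor facial selectivity, or reduction and β-acyloxy elimination at nickel may compete. The fallback sets out from 5 and returns at 7. Photoredox decarboxylative alkynylation of the free acid (Ir[dF(CF3)ppy]2(dtbbpy)PF6, cesium benzoate, blue light, 1-[(triisopropylsilyl)ethynyl]-1,2-benziodoxol-3(1H)-one) should give the C5-silylalkyne F3 by metal-free radical trapping on the same α-face. Buffered TBAF gives the terminal alkyne F4. Semihydrogenation (H2, Pd/CaCO3 poisoned with Pb(OAc)2, quinoline) gives 7.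

Step 7. Both partners are electron-poor, so the cycloaddition may be sluggish and dimerisation or polymerisation of 3 may win. The fallback sets out from 8 (with 3) and returns at 9. Luche reduction (NaBH4, CeCl3·7H2O, MeOH, −78 °C) gives the dienol F5, and TBSCl/imidazole gives the silyl ether F6, now an electron-rich diene. Cycloaddition with 3 promoted by Me2AlCl at −78 to −20 °C should give the adduct F7 with the same regiochemistry and facial sense. HF·pyridine gives the alcohol F8, and DMP oxidation gives 9.

Further compounds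
F1 | step 10 | Se-phenyl selenoester of 11 | O=C([Se]c1ccccc1)C1=C2[C@H](CC[C@H]3C(=C)C(=O)O[C@@H]3[C@@H]2C=C)CC[C@]14C(=O)C[C@H]5C(=C)CC[C@H]6C(=C)C(=O)O[C@@H]6[C@H]54
F2 | step 10 | 15-phenylselanyl-4,15-dihydro derivative of 13 (C4 unspecified) | c1ccccc1[Se]CC1C(=O)C2=C3[C@H](CC[C@H]4C(=C)C(=O)O[C@@H]4[C@H]13)CC[C@]21C(=O)C[C@H]2C(=C)CC[C@H]3C(=C)C(=O)O[C@@H]3[C@H]21
F3 | step 5 | C5-[(triisopropylsilyl)ethynyl] seco-aldehyde | O=CC[C@H]1C(=C)CC[C@H]2C(=C)C(=O)O[C@@H]2[C@@H]1C#C[Si](C(C)C)(C(C)C)C(C)C
F4 | step 5 | C5-ethynyl seco-aldehyde | O=CC[C@H]1C(=C)CC[C@H]2C(=C)C(=O)O[C@@H]2[C@@H]1C#C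
F5 | step 7 | (2E)-seco-dienol | OC/C=C1/C(=C)CC[C@H]2C(=C)C(=O)O[C@@H]2[C@@H]1C=C
F6 | step 7 | TBS ether of the seco-dienol | CC(C)(C)[Si](C)(C)OC/C=C1/C(=C)CC[C@H]2C(=C)C(=O)O[C@@H]2[C@@H]1C=C
F7 | step 7 | Diels–Alder adduct silyl ether (C2 unspecified) | CC(C)(C)[Si](C)(C)OCC1C2=C(CC[C@H]3C(=C)C(=O)O[C@@H]3[C@@H]2C=C)CC[C@]14C(=O)C[C@H]5C(=C)CC[C@H]6C(=C)C(=O)O[C@@H]6[C@H]54
F8 | step 7 | Diels–Alder adduct primary alcohol (C2 unspecified) | OCC1C2=C(CC[C@H]3C(=C)C(=O)O[C@@H]3[C@@H]2C=C)CC[C@]14C(=O)C[C@H]5C(=C)CC[C@H]6C(=C)C(=O)O[C@@H]6[C@H]54
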